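- Wednesday's flask at 68 °C made more target in 15.0 min than Thursday's at 25 °C did in 90.0 min, 23 % against 2 %, so I took seriously your hunch that heat was the lever for a quick number.

| setting | Thursday's | Wednesday's | Monday's | winter | summer | midnight | dawn |
|---|---|---|---|---|---|---|---|
| starting material | 0.070 M | 0.11 M | 0.050 M | 0.050 M | 0.050 M | 0.050 M | 0.050 M |
| reagent | 0.060 M | 0.060 M | 0.060 M | 0.0600 M | 0.0600 M | 0.0600 M | 0.0600 M |
| free catalyst | 5 mM | 5 mM | 5 mM | 5.0 mM | 5.0 mM | 5.0 mM | 5.0 mM |
| second catalyst | 7.5 mM | 7.5 mM | 11 mM | 7.5 mM | 7.5 mM | 7.5 mM | 7.5 mM |
| temperature | 25 °C | 68 °C | 25 °C | 30 °C | 55 °C | 80 °C | 105 °C |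
| remark | run made earlier | run made earlier | run made earlier |  |  |  |  |
| time |  |  |  | 80 min | 80 min | 80 min | 80 min |

- Thursday's (time / min: target / %): 8.00: 0; 12.0: 1; 20.0: 0; 40.0: 2; 60.0: 4; 90.0: 2
- Wednesday's (time / min: target / %): 1.33: 0; 2.00: 0; 3.00: 1; 6.00: 9; 10.0: 19; 15.0: 23
- Monday's (time / min: target / %): 8.00: 0; 25.0: 1; 40.0: 0; 60.0: 5; 90.0: 2

(readings scatter by 2 percentage points)

* which flask leads in amount of target, in percent of the starting material charged ("all alike" within 1.5 percentage points) (winter / summer / midnight / dawn / all alike)
* how much target is there at the end, in percent of the starting material charged: winter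
* how much target is there at the end, in percent of the starting material charged: summer
* how much target is there at the end, in percent of the starting material charged: midnight
* how much target is there at the end, in percent of the starting material charged: dawn



- Starting material was the limiting reagent, 0.050 M against 0.0600 M of reagent, so, taking one reagent per target, I wrote c(target) as the charge minus c(starting material) and watched what remained of that charge.
- Between 6.00 min and 10.0 min, Wednesday's readings put the starting material not yet turned into target at 91.0 % and then 81.0 % of its charge, so the logarithm of that fall over the interval gave 0.0291 min⁻¹, which I called the clearing share: the part of the remaining starting material turned per minute, a pseudo-first-order constant. It was a reading and carried their scatter of 2 percentage points.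
- Held for 80 min, that share left exp(−share × time) of the charge, so I reckoned 90.3 % target, and midnight, hotter than Wednesday's, as no lower.
- The forecast differed: winter 5 %, summer 42 %, midnight 55 %, dawn 42 %, with midnight leading, and it read Wednesday's late slowing as “possibly from catalyst death”.
- The flasks gave winter 5.04 %, summer 42.7 %, midnight 94.9 % and dawn 88.6 %, so midnight led, 40 points above the forecast's figure, with free catalyst still at 100 % and starting material down to 1.90 %.

    starting material + free catalyst ⇌ free catalyst + intermediate (K = 1.20, k = 0.180 M⁻¹ s⁻¹, Ea = 77.0 kJ mol⁻¹, ΔH = −23.0 kJ mol⁻¹)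
    reagent + second catalyst + intermediate → second catalyst + target (k = 58.0 M⁻² s⁻¹, Ea = 43.0 kJ mol⁻¹)
    intermediate → side product (k = 4.10 × 10⁻⁴ s⁻¹, Ea = 110 kJ mol⁻¹)
    (constants at 80 °C)

- Midnight's state at 40.0 min gave a clearing share of 0.0510 min⁻¹, 1.75 times Wednesday's reading, which leaves 1.69 % at 80 min against the 1.90 % midnight held. Dawn stayed below midnight because intermediate went to side product, 11.4 % of the charge, and the same run without that step gave >99.9 %. Winter's conversion of 5.55 % in 80 min gives a share of 7.137 × 10⁻⁴ min⁻¹, which leaves 80.7 % at 5.0 h, and winter read at that time held 81 %.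

The numbers in the tables stem from a simulated flask with constants of no real substance, noise included.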